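**Plan**

1. The target is read as fisetinidol-(4α→6)-[fisetinidol-(4α→8)]-4'-O-methylcatechin: lower unit (2R,3S), each upper unit (2R,3S,4S).
2. Retrosynthetic cuts, in order: the two interflavanyl bonds C4(upper)–C6 and C4(upper)–C8; then, in the lower unit, the aryl ether bond O1–C8a of ring C; then C2–C1' (to ring B) and C4–C4a (to ring A).
3. Forward: ring A bromide → C4–C4a by epoxide opening → C2–C1' by ketone synthesis → reduction → ring C closed at O1–C8a → debenzylation → both fisetinidol units attached in one operation.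
4. Enabling feature: C8a of ring A is ortho to C4a (which carries the C4–C3–C2 chain) and meta to O5 and O7. Ring A can therefore enter as a 3,5-dioxygenated aryl bromide whose C–Br carbon becomes C8a, while O1 arrives on C2. No bond at C2 or C3 is broken, so the easily ionised 4-methoxybenzylic C2–O bond is never put at risk.
5. Stereochemistry: lower C3 from methyl (S)-glycidate; lower C2 by chelation-controlled ketone reduction (anti); upper C2 and C3 from natural (2R,3R)-fustin; both upper C4 by attack on the flavan-4-yl cation anti to the C3 hydroxyl.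

Key step: step 7

Remark: (2R,3R)-fustin (2,3-trans-dihydrofisetin) is taken as a purchasable natural product of defined configuration.

**Route**

Step 1
Reactants: 1 1,3-bis(benzyloxy)-5-bromobenzene
Product: 2 1,5-bis(benzyloxy)-3-bromo-2-iodobenzene
Conditions: NIS, TFA (cat.), MeCN, 0 °C to rt
Reagents that add atoms: N-iodosuccinimide, O=C1CCC(=O)N1I
Why: Electrophilic aromatic iodination should enter at the carbon ortho to bromine, which is para to one benzyloxy group and ortho to the other and is less hindered than the carbon between the two benzyloxy groups, so that iodine marks the future C4a and bromine the future C8a.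

Step 2
Reactants: 2 1,5-bis(benzyloxy)-3-bromo-2-iodobenzene, 3 methyl (S)-glycidate
Product: 5 methyl (S)-3-[2,4-bis(benzyloxy)-6-bromophenyl]-2-hydroxypropanoate, via arylmagnesium chloride 4 (not isolated)
Conditions: iPrMgCl·LiCl, THF, −20 °C; then CuI (10 mol%), 3, −30 to 0 °C; aq NH4Cl
Reagents that add atoms: none
Why: Iodine–magnesium exchange is much faster at C–I than at C–Br and the ortho-bromoaryl Grignard reagent should resist aryne formation at low temperature; its copper-catalysed SN2 opening of the epoxide at the unsubstituted C3 forms the C4–C4a bond and leaves the stereocenter (future C3, S) untouched.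

Step 3
Reactants: 5 methyl (S)-3-[2,4-bis(benzyloxy)-6-bromophenyl]-2-hydroxypropanoate
Product: 6 methyl (S)-2-(benzyloxy)-3-[2,4-bis(benzyloxy)-6-bromophenyl]propanoate
Conditions: BnBr, Ag2O, Et2O, rt, dark
Reagents that add atoms: benzyl bromide, BrCc1ccccc1
Why: Williamson etherification promoted by Ag2O runs without a strong base, so the α-hydroxy ester should be benzylated without enolisation; the S centre is kept and the future O3 is masked so that only O1 can later reach ring A.

Step 4
Reactants: 6 methyl (S)-2-(benzyloxy)-3-[2,4-bis(benzyloxy)-6-bromophenyl]propanoate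
Product: 7 (S)-2-(benzyloxy)-3-[2,4-bis(benzyloxy)-6-bromophenyl]-N-methoxy-N-methylpropanamide
Conditions: MeNHOMe·HCl, iPrMgCl, THF, −20 °C
Reagents that add atoms: N,O-dimethylhydroxylamine hydrochloride, CNOC.Cl
Why: Weinreb amide formation by aminolysis of the ester with the chloromagnesium amide proceeds at low temperature, where neither epimerisation of the α-alkoxy centre nor bromine–magnesium exchange at the electron-rich aryl bromide is expected.

Step 5
Reactants: 7 (S)-2-(benzyloxy)-3-[2,4-bis(benzyloxy)-6-bromophenyl]-N-methoxy-N-methylpropanamide, 8 2-(benzyloxy)-4-bromo-1-methoxybenzene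
Product: 10 (S)-2-(benzyloxy)-1-[3-(benzyloxy)-4-methoxyphenyl]-3-[2,4-bis(benzyloxy)-6-bromophenyl]propan-1-one, via arylmagnesium bromide 9 (not isolated)
Conditions: 8, Mg, THF, rt; then 7, THF, 0 °C; aq NH4Cl
Reagents that add atoms: none
Why: Weinreb ketone synthesis: the aryl Grignard reagent adds once because the chelated tetrahedral adduct survives until work-up, which forms the C2–C1' bond with the ring B pattern (3-benzyloxy, 4-methoxy) fixed from the start.

Step 6
Reactants: 10 (S)-2-(benzyloxy)-1-[3-(benzyloxy)-4-methoxyphenyl]-3-[2,4-bis(benzyloxy)-6-bromophenyl]propan-1-one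
Product: 11 (1R,2S)-2-(benzyloxy)-1-[3-(benzyloxy)-4-methoxyphenyl]-3-[2,4-bis(benzyloxy)-6-bromophenyl]propan-1-ol
Conditions: Zn(BH4)2 (made from ZnCl2 and NaBH4 in Et2O), Et2O, −20 °C; aq NH4Cl
Reagents that add atoms: none
Why: Chelation-controlled hydride reduction (Cram chelate model): zinc bridges the carbonyl oxygen and the α-benzyloxy oxygen and hydride is delivered to the face that carries the α-hydrogen, which should set the new carbinol centre (future C2) as R, anti to the benzyloxy group.

Step 7
Reactants: 11 (1R,2S)-2-(benzyloxy)-1-[3-(benzyloxy)-4-methoxyphenyl]-3-[2,4-bis(benzyloxy)-6-bromophenyl]propan-1-ol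
Product: 12 (2R,3S)-3,5,7-tris(benzyloxy)-2-[3-(benzyloxy)-4-methoxyphenyl]chromane
Conditions: CuI (10 mol%), 3,4,7,8-tetramethyl-1,10-phenanthroline (20 mol%), Cs2CO3, toluene, 110 °C
Reagents that add atoms: none
Why: The cesium alkoxide of the C2 hydroxyl binds monovalent copper, the tethered aryl bromide adds oxidatively to give a seven-membered aryl(alkoxo) metallacycle of trivalent copper, and reductive elimination forms the O1–C8a bond; this is an intramolecular Ullmann-type O-arylation, the reaction type known for copper- or palladium-catalysed cyclisation of 3-(2-bromoaryl)propanols to chromans. Ring C closes as a six-membered ring in a 6-exo sense at the carbon that loses bromide. No stereocenter is created: C2 and C3 are carried through with retention because neither the C2–O nor the C3–O bond is broken, which matters here because the 4-methoxyphenyl group makes C2 prone to ionise in closures through the O1–C2 bond. The step needs O1 and not O3 to react, which the benzyl ether on O3 secures by excluding the five-membered dihydrobenzofuran closure; copper is preferred to palladium because the copper alkoxide of a secondary benzylic alcohol should not undergo β-hydride elimination to the ketone. The two benzyloxy groups of ring A are meta to the C–Br carbon, so they do not deactivate it by resonance donation.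

Step 8
Reactants: 12 (2R,3S)-3,5,7-tris(benzyloxy)-2-[3-(benzyloxy)-4-methoxyphenyl]chromane
Product: 13 (2R,3S)-2-(3-hydroxy-4-methoxyphenyl)chromane-3,5,7-triol (4'-O-methylcatechin)
Conditions: H2 (1 atm), Pd(OH)2/C, THF/MeOH, rt
Reagents that add atoms: none
Why: Catalytic hydrogenolysis should cleave all four benzyl ethers while the methyl ether and the cyclic C2–O1 bond of the chroman stay intact under these mild conditions, and no stereocenter is touched.

Step 9
Reactants: 14 (2R,3R)-fustin
Product: 15 (2R,3S,4R)-2-(3,4-dihydroxyphenyl)chromane-3,4,7-triol (2,3-trans-3,4-trans-leucofisetinidin)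
Conditions: NaBH4, EtOH, 0 °C to rt; neutral work-up
Reagents that add atoms: none
Why: Borohydride reduction of the chromanone carbonyl by axial hydride delivery to the ring with equatorial 2-aryl and 3-hydroxyl groups should give mainly the equatorial C4 alcohol (3,4-trans), and the C4 configuration is in any case lost in the next step.

Step 10
Reactants: 13 (2R,3S)-2-(3-hydroxy-4-methoxyphenyl)chromane-3,5,7-triol, 15 (2R,3S,4R)-2-(3,4-dihydroxyphenyl)chromane-3,4,7-triol
Product: 18 fisetinidol-(4α→6)-[fisetinidol-(4α→8)]-4'-O-methylcatechin (target), via fisetinidol-(4α→8)-4'-O-methylcatechin 16 (not isolated), via fisetinidol-(4α→6)-4'-O-methylcatechin 17 (not isolated)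
Conditions: 15 (2.5 equiv), 0.1 M aq HCl, rt, N2; Sephadex LH-20 (EtOH)
Reagents that add atoms: none
Why: Biomimetic Friedel–Crafts alkylation: dilute acid ionises the C4 hydroxyl of 15 to a benzylic cation stabilised by the para 7-hydroxyl, and this cation is captured at C8 and then C6 of the phloroglucinol-type ring A of 13, each time on the face anti to the C3 hydroxyl so that both new C4 centres should be 3,4-trans (4α, S), while the much less nucleophilic resorcinol-type rings of the fisetinidol units limit self-condensation; minor 4β epimers and lower adducts would be removed by chromatography.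

**Compound list**

1 | 1,3-bis(benzyloxy)-5-bromobenzene | Brc1cc(OCc2ccccc2)cc(OCc2ccccc2)c1 | starting material
2 | 1,5-bis(benzyloxy)-3-bromo-2-iodobenzene | Ic1c(Br)cc(OCc2ccccc2)cc1OCc1ccccc1 | intermediate
3 | methyl (S)-glycidate, methyl (2S)-oxirane-2-carboxylate | COC(=O)[C@@H]1CO1 | starting material
4 | [2,4-bis(benzyloxy)-6-bromophenyl]magnesium chloride | Cl[Mg]c1c(Br)cc(OCc2ccccc2)cc1OCc1ccccc1 | intermediate
5 | methyl (S)-3-[2,4-bis(benzyloxy)-6-bromophenyl]-2-hydroxypropanoate | COC(=O)[C@@H](O)Cc1c(Br)cc(OCc2ccccc2)cc1OCc1ccccc1 | intermediate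
6 | methyl (S)-2-(benzyloxy)-3-[2,4-bis(benzyloxy)-6-bromophenyl]propanoate | COC(=O)[C@@H](OCc1ccccc1)Cc1c(Br)cc(OCc2ccccc2)cc1OCc1ccccc1 | intermediate
7 | (S)-2-(benzyloxy)-3-[2,4-bis(benzyloxy)-6-bromophenyl]-N-methoxy-N-methylpropanamide | CON(C)C(=O)[C@@H](OCc1ccccc1)Cc1c(Br)cc(OCc2ccccc2)cc1OCc1ccccc1 | intermediate
8 | 2-(benzyloxy)-4-bromo-1-methoxybenzene | COc1ccc(Br)cc1OCc1ccccc1 | starting material
9 | [3-(benzyloxy)-4-methoxyphenyl]magnesium bromide | COc1ccc([Mg]Br)cc1OCc1ccccc1 | intermediate
10 | (S)-2-(benzyloxy)-1-[3-(benzyloxy)-4-methoxyphenyl]-3-[2,4-bis(benzyloxy)-6-bromophenyl]propan-1-one | COc1ccc(cc1OCc1ccccc1)C(=O)[C@@H](OCc1ccccc1)Cc1c(Br)cc(OCc2ccccc2)cc1OCc1ccccc1 | intermediate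
11 | (1R,2S)-2-(benzyloxy)-1-[3-(benzyloxy)-4-methoxyphenyl]-3-[2,4-bis(benzyloxy)-6-bromophenyl]propan-1-ol | COc1ccc(cc1OCc1ccccc1)[C@@H](O)[C@@H](OCc1ccccc1)Cc1c(Br)cc(OCc2ccccc2)cc1OCc1ccccc1 | intermediate
12 | (2R,3S)-3,5,7-tris(benzyloxy)-2-[3-(benzyloxy)-4-methoxyphenyl]chromane | COc1ccc([C@H]2Oc3cc(OCc4ccccc4)cc(OCc4ccccc4)c3C[C@@H]2OCc2ccccc2)cc1OCc1ccccc1 | intermediate
13 | (2R,3S)-2-(3-hydroxy-4-methoxyphenyl)chromane-3,5,7-triol (4'-O-methylcatechin) | COc1ccc([C@H]2Oc3cc(O)cc(O)c3C[C@@H]2O)cc1O | intermediate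
14 | (2R,3R)-fustin, (2R,3R)-2-(3,4-dihydroxyphenyl)-3,7-dihydroxychroman-4-one | O=C1c2ccc(O)cc2O[C@H](c2ccc(O)c(O)c2)[C@H]1O | starting material
15 | (2R,3S,4R)-2-(3,4-dihydroxyphenyl)chromane-3,4,7-triol | O[C@@H]1c2ccc(O)cc2O[C@H](c2ccc(O)c(O)c2)[C@H]1O | intermediate
16 | fisetinidol-(4α→8)-4'-O-methylcatechin | COc1ccc([C@H]2Oc3c(c(O)cc(O)c3[C@@H]3c4ccc(O)cc4O[C@H](c4ccc(O)c(O)c4)[C@H]3O)C[C@@H]2O)cc1O | intermediate
17 | fisetinidol-(4α→6)-4'-O-methylcatechin | COc1ccc([C@H]2Oc3cc(O)c([C@@H]4c5ccc(O)cc5O[C@H](c5ccc(O)c(O)c5)[C@H]4O)c(O)c3C[C@@H]2O)cc1O | intermediate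
18 | fisetinidol-(4α→6)-[fisetinidol-(4α→8)]-4'-O-methylcatechin, (2R,3S)-6,8-bis[(2R,3S,4S)-2-(3,4-dihydroxyphenyl)-3,7-dihydroxychroman-4-yl]-2-(3-hydroxy-4-methoxyphenyl)chromane-3,5,7-triol | COc1ccc([C@H]2Oc3c(c(O)c([C@@H]4c5ccc(O)cc5O[C@H](c5ccc(O)c(O)c5)[C@H]4O)c(O)c3[C@@H]3c4ccc(O)cc4O[C@H](c4ccc(O)c(O)c4)[C@H]3O)C[C@@H]2O)cc1O | target

**Count and risks**

Total step count: 10. Longest linear sequence: 9 steps (steps 1 to 8, then step 10).

Steps most likely to fail:

Step 2. The hindered ortho-bromoaryl Grignard reagent may lose magnesium halide to an aryne on warming, or may attack the ester carbonyl in place of the epoxide. The fallback sets out from 1 and comes back at 7. Vilsmeier–Haack formylation of 1 (POCl3, DMF) should give 2,4-bis(benzyloxy)-6-bromobenzaldehyde F1. Reduction with NaBH4 would give [2,4-bis(benzyloxy)-6-bromophenyl]methanol F2, and PBr3 would give 1,5-bis(benzyloxy)-3-bromo-2-(bromomethyl)benzene F3, to be used at once. In parallel, (R)-4-benzyloxazolidin-2-one would be N-acylated with benzyloxyacetyl chloride (n-BuLi, THF, −78 °C) to (R)-4-benzyl-3-[(benzyloxy)acetyl]oxazolidin-2-one F4. Alkylation of the sodium enolate of F4 (NaN(SiMe3)2, THF, −78 °C) with F3 is an oxazolidinone auxiliary alkylation in which the benzyl group of the auxiliary shields one enolate face. It should give (R)-4-benzyl-3-[(S)-2-(benzyloxy)-3-[2,4-bis(benzyloxy)-6-bromophenyl]propanoyl]oxazolidin-2-one F5. Transamination with MeNHOMe·HCl and AlMe3 would then deliver 7.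

Step 7. Oxidative addition of the electron-rich aryl bromide may be slow, so that reductive loss of bromine or base-induced decomposition overtakes C–O bond formation. The fallback sets out from 11 and comes back at 12, and closes ring C through the O1–C2 bond instead. Bromine–lithium exchange on the lithium alkoxide of 11 (n-BuLi, 2.2 equiv, THF, −78 °C), borylation with B(OMe)3 and oxidation (H2O2, NaOH) should give (1R,2S)-2-(benzyloxy)-1-[3-(benzyloxy)-4-methoxyphenyl]-3-[2,4-bis(benzyloxy)-6-hydroxyphenyl]propan-1-ol F6. Catalytic TsOH in CH2Cl2 at 0 °C would ionise the 4-methoxybenzylic alcohol, and the phenol would trap the cation. The 2,3-trans chroman 12, with both substituents pseudo-equatorial, should predominate and would be separated from its 2,3-cis isomer.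

Step 10. The second alkylation at the hindered C6 may stay incomplete, attack on the wrong face of the cation may occur at either C4, and acid-driven self-condensation of the diol may compete. The fallback sets out from 15 and comes back at 18. Thiolysis of 15 with phenylmethanethiol (AcOH, EtOH, reflux) should give 4α-(benzylsulfanyl)fisetinidol F7; either C4 epimer serves. Activation of F7 (2.5 equiv) with AgBF4 in THF at 0 °C in the presence of 13 would generate the same flavan-4-yl cation stoichiometrically under aprotic conditions, without aqueous acid. This should limit self-condensation and allow the two alkylations to be driven to completion to give 18.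

**Further compounds**

F1 | step 2 | 2,4-bis(benzyloxy)-6-bromobenzaldehyde | O=Cc1c(Br)cc(OCc2ccccc2)cc1OCc1ccccc1
F2 | step 2 | [2,4-bis(benzyloxy)-6-bromophenyl]methanol | OCc1c(Br)cc(OCc2ccccc2)cc1OCc1ccccc1
F3 | step 2 | 1,5-bis(benzyloxy)-3-bromo-2-(bromomethyl)benzene | BrCc1c(Br)cc(OCc2ccccc2)cc1OCc1ccccc1
F4 | step 2 | (R)-4-benzyl-3-[(benzyloxy)acetyl]oxazolidin-2-one | O=C1OC[C@@H](Cc2ccccc2)N1C(=O)COCc1ccccc1
F5 | step 2 | (R)-4-benzyl-3-[(S)-2-(benzyloxy)-3-[2,4-bis(benzyloxy)-6-bromophenyl]propanoyl]oxazolidin-2-one | O=C1OC[C@@H](Cc2ccccc2)N1C(=O)[C@@H](OCc1ccccc1)Cc1c(Br)cc(OCc2ccccc2)cc1OCc1ccccc1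
F6 | step 7 | (1R,2S)-2-(benzyloxy)-1-[3-(benzyloxy)-4-methoxyphenyl]-3-[2,4-bis(benzyloxy)-6-hydroxyphenyl]propan-1-ol | COc1ccc(cc1OCc1ccccc1)[C@@H](O)[C@@H](OCc1ccccc1)Cc1c(O)cc(OCc2ccccc2)cc1OCc1ccccc1
F7 | step 10 | 4α-(benzylsulfanyl)fisetinidol, (2R,3R,4R)-4-(benzylsulfanyl)-2-(3,4-dihydroxyphenyl)chromane-3,7-diol | C(c1ccccc1)S[C@@H]1c2ccc(O)cc2O[C@H](c2ccc(O)c(O)c2)[C@H]1O
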